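1. Beside this flask stand two neighbours, one with twice the free catalyst and one with 3.0 mM, and the question is what each has left to work with at the same conversion.

substrate 0.29 M; partner 0.174 M; free catalyst 29 mM

* the form that holds most of the catalyst when 20 % of the substrate are converted (resting dimer / free catalyst / spent catalyst)
* its share of the catalyst then
* factor on the rate of making product when 20 % of the substrate are converted if free catalyst is charged twice over
* factor on the rate when 20 % of the substrate are converted if free catalyst is charged at 3.0 mM instead

2. Fastest rung: pairs of free catalyst sit in balance with the resting dimer (35.1 /M), which counts as two. From the start I therefore have 14.4 mM free, half of the charge.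

3. Next rung: two free catalyst turn into spent catalyst (deactivation), with a first half-life by this step alone of 20.4 s.

4. Last rung: with substrate and partner taken halfway to the mark, each free catalyst gives product at 0.0684 /s. The 58.0 mM wanted then takes 58.8 s at the starting level. That is slower than the loss, so I cannot hold the catalyst constant.

5. So I drop time and divide the two rates. The catalyst budget, the product made while free catalyst falls by a factor e, is that rate over 2k, G = 20.1 mM. With K the dimer constant, the dimer adds a term: product/G = ln(start/[free catalyst]) + 4K(start − [free catalyst]). Here product/G is 2.88.

6. I go round. Leaving [free catalyst] out of the last term gives 6.11 mM, and putting that back gives 2.59 mM. The answers swing, so I restart from their geometric mean, 3.98 mM, which returns 3.50 mM. I commit to 3.73 mM free, which is 12.9 % of the catalyst, with 3.37 % in the dimer and 83.8 % spent.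

7. The forecast names spent catalyst at 85 %, with factors 2.4 and 0.053: “doubling the charge gives more than double because less time is needed”. Its share stands above my 83.8 % spent.

8. The simulation gives spent catalyst at 84.9 %, with factors 2.41 and 0.0532.

    substrate + partner + free catalyst → product + free catalyst, rate k1*[substrate]*[partner]*[free catalyst]/(1 + ([substrate]/sat1)) (sat1 = 0.496 M, k1 = 2.76 /M²/s)
    2 free catalyst → spent catalyst (k2 = 1.70 /M/s)
    2 free catalyst ⇌ resting dimer, settled at all times (K3 = 35.1 /M)

In this flask, catalyst loss has half of its turnover up to 3.00 min done by 0.461 min, earlier than product at 0.669 min. At 2.03 min the flask holds 84.9 % as spent catalyst. Its free catalyst at that moment, 3.51 mM, entered in the budget, pays for 59.1 mM, against the 58.0 mM made. The 3.0 mM flask has the same G at the same conversion but starts from 2.55 mM free. Going round gives 0.204 mM, then 0.198 mM, and that flask stands at 0.187 mM.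

Its constants stand for no real mixture; the flask was simulated.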